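## Analysis of the target

Target 12 is a flavanone: a benzo ring (ring A) fused to a 2,3-dihydro-4H-pyran-4-one (ring C: O1, C2, C3, C4, C4a, C8a), with a 3,4-dimethoxyphenyl group (ring B) on C2. Ring A is substituted at every carbon except C8: O1 at C8a, the ketone at C4a, a hydroxyl at C5 and methoxyls at C6 and C7. The C5 hydroxyl is hydrogen-bonded to the C4 carbonyl, which sets it apart from the two neighbouring methoxyls. There is one stereocentre, C2 (S); it is benzylic, bound to O1 and β to the ketone, and no second stereocentre can relay to it. C2 is also the weak point: base opens ring C by retro-oxa-Michael reaction to the achiral 2'-hydroxychalcone, and because ring B is a strong donor a strong Lewis acid can loosen the C2–O1 bond. The difficulty is therefore absolute control at an isolated benzylic ether carbon, together with telling the C5 oxygen from those at C6 and C7. The strategy rests on two features: C2 is flanked by O1 and the cation-stabilising ring B, so it is the natural carbon of an aryloxycarbenium ion, and C4a, ortho to O1 and the C5 oxygen and para to the C7 oxygen, is the most nucleophilic carbon of ring A. C3 and C4 between them form a two-carbon unit at the oxidation level of acetic acid, and if C5 keeps a methoxyl until the end, the ring A building block is symmetric with two identical ortho positions.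

## Retrosynthetic reasoning

**12 to 11.** The O–CH3 bond at C5 is cut last. With a methoxyl at C5, ring A can come from the symmetric phenol 4, so the ring closure has no regiochemical choice. The forward reaction has to remove one methyl group out of five; the C4 carbonyl peri to the C5 oxygen makes this possible by chelation to a boron trihalide.

**11 to 10.** The ketone is traced back to its dimethyl ketal. The ring-forming step delivers C4 at this level, and the ketal is expected to be the stable form under the conditions of that step. The forward reaction is a mild acid hydrolysis that must not open ring C.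

**10 to 6 and 7.** The bonds C2–C3 and C4–C4a are cut. Cutting C2–C3 leaves a cation at C2 that is stabilised by O1 and by ring B. Cutting C4–C4a is the reverse of a Friedel–Crafts reaction at the most electron-rich position of ring A. What remains between the two cuts is exactly the ketene acetal 7. A cut at O1–C2 would lead to an asymmetric oxa-Michael closure of a doubly ortho-substituted hydroxy enone, which is base-mediated and reversible. A cut at the C2–aryl bond is kept as the reserve route. The chosen cut gains ring C, two skeletal bonds and the stereocentre in one operation from a racemic acetal and an achiral alkene. The forward reaction has to ionise 6 by loss of its methoxy group and not of its aryloxy group, control the face of the planar cation through a chiral counter-anion, and close the ring before the second cation is captured otherwise.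

**6 to 3 and 4.** The acetal C–OAr bond is cut. The forward reaction is the O-alkylation of phenoxide 5, made from 4, by the α-chloro ether 3, the same reaction by which methoxymethyl aryl ethers are prepared. It has to occur at oxygen and not at the nucleophilic ring carbons of 5.

**3 to 2 to 1.** The chloro ether 3 comes from the dimethyl acetal 2 by exchange of one methoxy group for chloride with an acyl chloride, and 2 comes from aldehyde 1 by acetalisation. Both are functional-group changes on a commercial aldehyde and carry no selectivity problem.

## Alternatives that were turned down

**Alternative 1:** Ring A is taken apart completely (C8–C8a, C7–C8, C5–C6, C4a–C5). This leaves an enantiopure dihydropyranone with a diazoacetyl group on its enol ether carbon, the diazoketone A2, and the dialkoxyalkyne A3.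
- Forward key step: irradiation of A2 triggers a Wolff rearrangement to a vinylketene (C8–C8a). The ketene adds A3 in a [2+2] cycloaddition (C5–C6, C7–C8); four-electron ring opening and six-electron ring closure (C4a–C5) then give the phenol A1.
- For: the substitution pattern of ring A is fixed by the mechanism, and the C5 hydroxyl is born free from the ketene carbonyl, so no demethylation is needed. C2 can be set beforehand by an established catalytic asymmetric hetero-Diels–Alder reaction. On reliability of enantiocontrol and on the C5 problem this route is stronger than the chosen one.
- Against: the pyranone needs a carboxyl handle and its conversion to the diazoketone. The enone and ring B absorb light competitively. A3 loses its tert-butyl groups on warming, while the electrocyclic cascade needs heat. After the key step both tert-butyl ethers of A1 must be cleaved and two phenols methylated beside the chelated C5 hydroxyl without base, which would open ring C.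
- Comparison: it rebuilds a benzene ring that can be bought as 4 and needs roughly twice as many steps. The chosen strategy offers brevity and a ring A that arrives with all its oxygens in place.

**Alternative 2:** The cuts are C8a–O1 and C4–C4a, with reversed polarity at C4a: the aryne A5 and the enantiopure hydroxy ester A6.
- Forward key step: a fluoride source releases A5 from its ortho-silyl aryl triflate precursor. The alkoxide of A6 adds to the aryne carbon remote from the neighbouring methoxyl, which places the aryl anion at C4a. The anion attacks the ester (6-exo-trig acyl substitution) and gives A4, which is the same compound as 11.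
- For: C2 is set before the key step by asymmetric hydrogenation of a β-keto ester or an acetate aldol reaction, which is established and predictable. On enantiocontrol this route is clearly stronger. The aryne regiochemistry is governed by the flanking methoxyl, and the product joins the chosen route at its penultimate compound.
- Against: the aryne precursor takes about three steps from 4. Under basic fluoride conditions a benzylic β-hydroxy ester alkoxide can undergo retro-aldol cleavage or elimination to the cinnamate. The aryl anion can be quenched by the acidic α-hydrogens and then gives only the open aryl ether. The flavanone formed sits in a basic medium in which ring C opens and C2 is lost.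
- Comparison: about eight steps, with the stereocentre exposed to base at the end. The chosen strategy is shorter and keeps C2 under mildly acidic, aprotic conditions, at the price of an untested enantioselective step.

**Alternative 3:** Only C8a–O1 is cut, with ring A at the quinone oxidation level: the acylquinone A8, which carries the enantiopure β-hydroxy ketone side chain.
- Forward key step: the C2 hydroxyl adds in a 6-endo-trig oxa-Michael reaction to C8a, which is activated by both the side-chain carbonyl and the C5 quinone carbonyl. Tautomerisation gives the hydroquinone A7.
- For: the closure is fast, needs no base and does not touch C2, which is set earlier by known chemistry. On mildness of the ring closure it is at least as good as the chosen route, and on enantiocontrol it is stronger.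
- Against: A7 carries a hydroxyl at C8 that the target lacks. It has to be removed by selective sulfonylation of the non-chelated hydroxyl and reductive C–O cleavage, two extra steps. The quinone must be generated by oxidation next to the electron-rich ring B and a benzylic alcohol. A β-hydroxy ketone attached to a quinone dehydrates easily, and the ring A hydroquinone has to be built and acylated first.
- Comparison: about ten steps, with a detour through a higher oxidation state of ring A. The chosen strategy uses ring A at its final oxidation level and spends its risk on one step only.

Key step: step 4

Assumption: the sense of induction of the chiral squaramide–triflate ion pair cannot be predicted for this new cation, so the catalyst enantiomer that gives the 2S product is to be fixed by screening. A representative catalyst is 3-{[3,5-bis(trifluoromethyl)phenyl]amino}-4-({(2S)-3,3-dimethyl-1-oxo-1-[(2S)-2-(pyren-1-yl)pyrrolidin-1-yl]butan-2-yl}amino)cyclobut-3-ene-1,2-dione or its enantiomer.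

## Route

**Step 1**
Reactants: 1 3,4-dimethoxybenzaldehyde
Product: 2 4-(dimethoxymethyl)-1,2-dimethoxybenzene
Conditions: HC(OMe)3 (1.5 equiv), TsOH·H2O (1 mol%), MeOH, rt; then Et3N
Reagents that add atoms: trimethyl orthoformate, COC(OC)OC; methanol, CO
Why: Acid-catalysed acetalisation; the orthoformate consumes the water formed, so the equilibrium lies on the side of the acetal, and no other group of 1 reacts.

**Step 2**
Reactants: 2 4-(dimethoxymethyl)-1,2-dimethoxybenzene
Product: 3 4-[chloro(methoxy)methyl]-1,2-dimethoxybenzene (racemic)
Conditions: AcCl (1.1 equiv), SOCl2 (2 mol%), CH2Cl2, 0 °C to rt; volatiles removed, crude used at once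
Reagents that add atoms: acetyl chloride, CC(=O)Cl
Why: Acetal to α-chloro ether exchange: the acetal ionises, the acyl chloride takes up the methoxide as its methyl ester, and chloride closes on the oxocarbenium ion. Only volatiles have to be removed; the product is moisture-sensitive and very ionisable, so it is not purified.

**Step 3**
Reactants: 4 3,4,5-trimethoxyphenol; 3 4-[chloro(methoxy)methyl]-1,2-dimethoxybenzene (racemic)
Product: 6 5-[(3,4-dimethoxyphenyl)(methoxy)methoxy]-1,2,3-trimethoxybenzene (racemic), via sodium 3,4,5-trimethoxyphenoxide 5 (not isolated)
Conditions: NaH (1.05 equiv), DMF, 0 °C; then 3 (1.1 equiv) in THF, −20 to 0 °C; aq. NaHCO3 work-up, Et3N-deactivated silica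
Reagents that add atoms: none
Why: Williamson-type O-alkylation of a phenoxide by an α-chloro ether, as in the preparation of methoxymethyl aryl ethers; the free phenoxide in a dipolar solvent should react at oxygen with this hard, SN1-like electrophile. The mixed acetal is base-stable and acid-labile, hence the basic work-up; its acetal stereocentre is left racemic because the key step destroys it.

**Step 4**
Reactants: 6 5-[(3,4-dimethoxyphenyl)(methoxy)methoxy]-1,2,3-trimethoxybenzene (racemic); 7 1,1-dimethoxyethene
Product: 10 (S)-2-(3,4-dimethoxyphenyl)-4,4,5,6,7-pentamethoxychroman, via aryloxycarbenium triflate 8 (not isolated), via dimethoxycarbenium triflate 9 (not isolated)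
Conditions: Me3SiOTf (10 mol%), chiral squaramide (12 mol%), 7 (2.5 equiv, added over 2 h), t-BuOMe, −78 °C; then Et3N, aq. NaHCO3
Reagents that add atoms: none
Why: Proposed new method: the squaramide-bound Me3SiOTf should silylate the more basic, unhindered methoxy oxygen of 6 and expel Me3SiOMe, so that both enantiomers of racemic 6 converge on the planar aryloxycarbenium ion 8, held as a contact ion pair with the squaramide-bound triflate. Ketene acetal 7 then adds through its CH2 carbon to C2 of 8 (forming C2–C3 and the dimethoxycarbenium ion 9), and C4a, which is ortho to O1 and to the C5 methoxyl and para to the C7 methoxyl, attacks C4 of 9 (forming C4–C4a); loss of the C4a proton gives ketal 10. The closest known reaction types are the racemic Lewis-acid oxa-Povarov annulation of aryloxycarbenium ions with alkenes and the chiral hydrogen-bond-donor (anion-binding) catalysis of silyl enol ether and silyl ketene acetal additions to oxocarbenium ions; a ketene acetal as two-carbon partner of an enantioselective oxa-Povarov annulation has no precedent. Ring C closes by Friedel–Crafts alkylation in a 6-exo-trig mode at C4 (both C–O bonds of the dimethoxycarbenium unit stay outside the new ring while the arene bond C4a–C8a lies inside it), not by an endo closure. C2, the only stereocentre, is set in the C2–C3 bond formation and is controlled by the catalyst alone: the chiral anion complex and the aryl groups of the squaramide have to shield one face of 8. The step needs ionisation towards 8 and not towards the methoxycarbenium ion (hence a silyl Lewis acid and no Brønsted acid, which would protonate and expel the better leaving group, the aryloxide), ring closure of 9 faster than its capture by more 7 (slow addition of 7, triply activated C4a, six-membered ring), and a single site of closure (the two ortho positions of the aryloxy ring are equivalent by symmetry). The proton from C4a and the methoxy group from 6 are taken up by a second equivalent of 7 as trimethyl orthoacetate, which returns Me3SiOTf and keeps the medium free of protic acid until the amine quench.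

**Step 5**
Reactants: 10 (S)-2-(3,4-dimethoxyphenyl)-4,4,5,6,7-pentamethoxychroman
Product: 11 (S)-2-(3,4-dimethoxyphenyl)-5,6,7-trimethoxychroman-4-one
Conditions: 0.5 M aq. HCl, THF, 0 °C to rt
Reagents that add atoms: water, O
Why: Acid hydrolysis of a dimethyl ketal; the C4 cation is stabilised by the ortho and para oxygens of ring A, so dilute acid at or below room temperature should suffice, and without base ring C and C2 are not disturbed. Any enol ether formed by loss of a C3 proton from that cation hydrolyses to the same ketone.

**Step 6**
Reactants: 11 (S)-2-(3,4-dimethoxyphenyl)-5,6,7-trimethoxychroman-4-one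
Product: 12 (S)-5-hydroxy-2-(3,4-dimethoxyphenyl)-6,7-dimethoxychroman-4-one
Conditions: BCl3 (1.5 equiv, 1 M in CH2Cl2), CH2Cl2, −78 to −20 °C; then H2O
Reagents that add atoms: none
Why: Chelation-controlled ether cleavage: BCl3 binds the C4 carbonyl and the peri C5 methoxy oxygen in a six-membered chelate and chloride removes that methyl group alone; the methoxyls at C6, C7 and on ring B lack the neighbouring carbonyl and are kept by limiting reagent and temperature. Low temperature and a short reaction time protect C2, whose C2–O1 bond is the one a Lewis acid could loosen.

## Compound list

1 | 3,4-dimethoxybenzaldehyde | COc1ccc(C=O)cc1OC | starting material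
2 | 4-(dimethoxymethyl)-1,2-dimethoxybenzene | COc1ccc(C(OC)OC)cc1OC | intermediate
3 | 4-[chloro(methoxy)methyl]-1,2-dimethoxybenzene (racemic) | COc1ccc(C(Cl)OC)cc1OC | intermediate
4 | 3,4,5-trimethoxyphenol | COc1cc(O)cc(OC)c1OC | starting material
5 | sodium 3,4,5-trimethoxyphenoxide | [Na+].[O-]c1cc(OC)c(OC)c(OC)c1 | intermediate
6 | 5-[(3,4-dimethoxyphenyl)(methoxy)methoxy]-1,2,3-trimethoxybenzene (racemic) | COC(Oc1cc(OC)c(OC)c(OC)c1)c1ccc(OC)c(OC)c1 | intermediate
7 | 1,1-dimethoxyethene | C=C(OC)OC | starting material
8 | [(3,4-dimethoxyphenyl)methylidene](3,4,5-trimethoxyphenyl)oxonium trifluoromethanesulfonate | COc1ccc(C=[O+]c2cc(OC)c(OC)c(OC)c2)cc1OC.[O-]S(=O)(=O)C(F)(F)F | intermediate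
9 | (S)-[3-(3,4-dimethoxyphenyl)-1-methoxy-3-(3,4,5-trimethoxyphenoxy)propylidene](methyl)oxonium trifluoromethanesulfonate | COc1ccc([C@@H](Oc2cc(OC)c(OC)c(OC)c2)CC(OC)=[O+]C)cc1OC.[O-]S(=O)(=O)C(F)(F)F | intermediate
10 | (S)-2-(3,4-dimethoxyphenyl)-4,4,5,6,7-pentamethoxychroman | COc1ccc([C@@H]2CC(OC)(OC)c3c(cc(OC)c(OC)c3OC)O2)cc1OC | intermediate
11 | (S)-2-(3,4-dimethoxyphenyl)-5,6,7-trimethoxychroman-4-one | COc1ccc([C@@H]2CC(=O)c3c(cc(OC)c(OC)c3OC)O2)cc1OC | intermediate
12 | (S)-5-hydroxy-2-(3,4-dimethoxyphenyl)-6,7-dimethoxychroman-4-one | COc1ccc([C@@H]2CC(=O)c3c(cc(OC)c(OC)c3O)O2)cc1OC | target

## Step count and least certain steps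

Total step count: 6. Longest linear sequence: 6 steps (1 to 12); 4 enters in step 3 and 7 in step 4.

**Step 4 (key step).**
- What may go wrong: the most likely failure is poor facial selectivity. Cation 8 is planar, strongly stabilised and can exist as E and Z forms, and it is bound to the chiral anion only by ion pairing.
- Second: ionisation in the wrong direction, with loss of the aryloxide, would lead to an open-chain addition product and free phenol. The remedy inside the strategy would be a carboxylate in place of the methoxy leaving group, which is both the better nucleofuge and the poorer donor.
- Third: cation 9 may be captured by further 7 (oligomerisation) or collapse to the open-chain ester before C4a attacks. The excess of 7 may also add to the ionised product ketal, or Me3SiOTf may be lost through C-silylation of 7. A partial success in which only C2–C3 is formed could be completed by a separate Friedel–Crafts acylation.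
- Fallback (known chemistry), from 4 back to 11: C-acetylation of 4 with AcOH and BF3·OEt2 at 90 °C should give 1-(6-hydroxy-2,3,4-trimethoxyphenyl)ethan-1-one F1. Condensation with N,N-dimethylformamide dimethyl acetal in toluene at 100 °C gives the enaminone (E)-3-(dimethylamino)-1-(6-hydroxy-2,3,4-trimethoxyphenyl)prop-2-en-1-one F2. Acid (HCl, CH2Cl2) cyclises it to 5,6,7-trimethoxy-4H-chromen-4-one F3. Asymmetric 1,4-addition of 3,4-dimethoxyphenylboronic acid to F3, catalysed by [Rh(OH)(cod)]2 with an electron-poor atropisomeric bisphosphine of the MeO-BIPHEP family in toluene/H2O, gives 11. This is a known way to 2-arylchroman-4-ones; the route then continues with step 6.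

**Step 3 (with the handling of 3 from step 2).**
- What may go wrong: C-alkylation of the very electron-rich phenoxide by the cation-like electrophile, self-alkylation or hydrolysis of 3 before it is used, and loss of the acid-labile mixed acetal on silica.
- Fallback, from 4 back to 6, bypassing 2 and 3: 4 is benzylated with 3,4-dimethoxybenzyl chloride (K2CO3, DMF), an ordinary SN2 O-alkylation, to 5-[(3,4-dimethoxybenzyl)oxy]-1,2,3-trimethoxybenzene F4. Benzylic hydride abstraction with DDQ in CH2Cl2 containing MeOH and solid NaHCO3 at 0 °C generates the same aryloxycarbenium ion, which methanol captures as 6. This is the oxidative acetal formation known for methoxybenzyl ethers.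

**Step 6.**
- What may go wrong: erosion of the configuration at C2 by reversible opening of ring C on the boron-chelated ketone, favoured by the donor ring B, and over-demethylation at C6 if the reagent or temperature is too high.
- Fallback, from 4 to 12, removing the methyl group before the stereocentre exists: 4 is taken through F1 and F2 to chromone F3 as described for step 4. BCl3 in CH2Cl2 cleaves the chelated methyl ether of the achiral chromone to 5-hydroxy-6,7-dimethoxy-4H-chromen-4-one F5. Benzylation (BnBr, K2CO3, DMF) gives 5-(benzyloxy)-6,7-dimethoxy-4H-chromen-4-one F6. The rhodium-catalysed asymmetric 1,4-addition of 3,4-dimethoxyphenylboronic acid ([Rh(OH)(cod)]2, chiral bisphosphine) gives (S)-5-(benzyloxy)-2-(3,4-dimethoxyphenyl)-6,7-dimethoxychroman-4-one F7. Hydrogenolysis (H2, Pd/C, EtOAc) under neutral conditions gives 12.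

**Step 5.**
- What may go wrong: slow hydrolysis of the hindered ketal, which would call for stronger acid or heat, and then acid-promoted opening of ring C with loss of configuration at C2.
- Fallback, from 10 directly to 12: non-aqueous cleavage with BCl3 (3 equiv, CH2Cl2, −78 to −20 °C) should convert the ketal into the ketone by chloride attack on the O-methyl oxocarbenium ion and then remove the C5 methyl group by chelation in the same flask. Steps 5 and 6 are thereby merged and no new compound is isolated.

## Further compounds

F1 | step 4 | 1-(6-hydroxy-2,3,4-trimethoxyphenyl)ethan-1-one | CC(=O)c1c(O)cc(OC)c(OC)c1OC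
F2 | step 4 | (E)-3-(dimethylamino)-1-(6-hydroxy-2,3,4-trimethoxyphenyl)prop-2-en-1-one | CN(C)/C=C/C(=O)c1c(O)cc(OC)c(OC)c1OC
F3 | step 4 | 5,6,7-trimethoxy-4H-chromen-4-one | COc1cc2occc(=O)c2c(OC)c1OC
F4 | step 3 | 5-[(3,4-dimethoxybenzyl)oxy]-1,2,3-trimethoxybenzene | COc1ccc(COc2cc(OC)c(OC)c(OC)c2)cc1OC
F5 | step 6 | 5-hydroxy-6,7-dimethoxy-4H-chromen-4-one | COc1cc2occc(=O)c2c(O)c1OC
F6 | step 6 | 5-(benzyloxy)-6,7-dimethoxy-4H-chromen-4-one | COc1cc2occc(=O)c2c(OCc3ccccc3)c1OC
F7 | step 6 | (S)-5-(benzyloxy)-2-(3,4-dimethoxyphenyl)-6,7-dimethoxychroman-4-one | COc1ccc([C@@H]2CC(=O)c3c(cc(OC)c(OC)c3OCc4ccccc4)O2)cc1OC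
F0 | step 5 | none | none
A1 | alternative 1 | (S)-6,7-di-tert-butoxy-5-hydroxy-2-(3,4-dimethoxyphenyl)chroman-4-one | COc1ccc([C@@H]2CC(=O)c3c(cc(OC(C)(C)C)c(OC(C)(C)C)c3O)O2)cc1OC
A2 | alternative 1 | (S)-6-(2-diazoacetyl)-2-(3,4-dimethoxyphenyl)-2,3-dihydro-4H-pyran-4-one | COc1ccc([C@@H]2CC(=O)C=C(C(=O)C=[N+]=[N-])O2)cc1OC
A3 | alternative 1 | di-tert-butoxyethyne | CC(C)(C)OC#COC(C)(C)C
A4 | alternative 2 | (S)-2-(3,4-dimethoxyphenyl)-5,6,7-trimethoxychroman-4-one | COc1ccc([C@@H]2CC(=O)c3c(cc(OC)c(OC)c3OC)O2)cc1OC
A5 | alternative 2 | 3,4,5-trimethoxybenzyne | COC1=C(OC)C(OC)=CC#C1
A6 | alternative 2 | methyl (S)-3-(3,4-dimethoxyphenyl)-3-hydroxypropanoate | COc1ccc([C@@H](O)CC(=O)OC)cc1OC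
A7 | alternative 3 | (S)-5,8-dihydroxy-6,7-dimethoxy-2-(3,4-dimethoxyphenyl)chroman-4-one | COc1ccc([C@@H]2CC(=O)c3c(O)c(OC)c(OC)c(O)c3O2)cc1OC
A8 | alternative 3 | (S)-2-[3-(3,4-dimethoxyphenyl)-3-hydroxypropanoyl]-5,6-dimethoxycyclohexa-2,5-diene-1,4-dione | COc1ccc([C@@H](O)CC(=O)C2=CC(=O)C(OC)=C(OC)C2=O)cc1OC
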